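Numbering: ring A C1 OH, C2 OAr, C4 CH2; ring B C1 O, C4 CH2; ring C C1 CH2, C2 OAr, C3 OH; ring D C1 O, C3 CH2.
Enabling feature: rings A and B are two 4-alkylphenols, and their link runs from the oxygen on C1 of ring B to C2 of ring A, next to the C1 hydroxyl. This is the ortho C–O phenol-coupling (isodityrosine) pattern, so the bond can be made by oxidising ring A.
Cuts, last-made first: O–CH3 on ring C and three steering C–halogen bonds; C2(A)–O(B), which opens the macrocycle; the B–C ethano bridge (Wittig, then diimide); C2(C)–O(D) (SNAr); the D–A ethano bridge (Wittig, then diimide).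
Forward: D is joined to A, C is attached to the ring D oxygen, B is added, both alkenes are saturated and the two halophenols are freed. The only ring formed, the 18-membered macrocycle, then closes by oxidation, and dehalogenation and demethylation finish the synthesis.
Stereochemistry: the target has no stereocentre and no alkene; alkene geometries and the sp3 centres of the dienone intermediates are erased on the way.

Key step: step 11

Remark: the Wittig alkenes are carried forward as E/Z mixtures and the dienones of the key step are racemic and transient, so their SMILES carry no stereo descriptor.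

Step 1
Reactants: 1 3-hydroxybenzyl alcohol
Product: 2 (3-hydroxybenzyl)triphenylphosphonium bromide
Conditions: PPh3·HBr, MeCN, reflux
Reagents that add atoms: triphenylphosphine hydrobromide, [Br-].c1ccc(cc1)[PH+](c1ccccc1)c1ccccc1
Why: Phosphonium salt formation from a benzylic alcohol with PPh3·HBr (acid-assisted substitution of water by bromide and then by phosphine) is routine for hydroxybenzyl alcohols, and the meta phenol needs no protection because it cannot expel the phosphine as a quinone methide.

Step 2
Reactants: 3 3,5-dibromo-4-hydroxybenzaldehyde
Product: 4 3,5-dibromo-4-(methoxymethoxy)benzaldehyde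
Conditions: MOMCl, K2CO3, acetone, 0 °C to rt
Reagents that add atoms: chloromethyl methyl ether (MOMCl), COCCl
Why: Williamson-type O-alkylation: the acidic dihalophenol is fully ionised by carbonate and the small, very reactive MOMCl reaches the flanked oxygen, which masks a proton that would quench the ylide and a phenoxide that would deactivate the aldehyde.

Step 3
Reactants: 2 (3-hydroxybenzyl)triphenylphosphonium bromide; 4 3,5-dibromo-4-(methoxymethoxy)benzaldehyde
Product: 6 3-{2-[3,5-dibromo-4-(methoxymethoxy)phenyl]ethenyl}phenol (E/Z mixture), via potassium phenoxide ylide 5 (not isolated)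
Conditions: KOtBu (2.2 equiv), THF, 0 °C; then 4, 0 °C to rt; aq NH4Cl
Reagents that add atoms: none
Why: Wittig olefination with a semi-stabilised benzylic ylide, in which the second equivalent of base only parks the meta phenol as its phenoxide, KOtBu (no alkyllithium) leaves the C–Br bonds untouched, and the alkene geometry does not matter because step 9 saturates it.

Step 4
Reactants: 6 3-{2-[3,5-dibromo-4-(methoxymethoxy)phenyl]ethenyl}phenol; 7 2-fluoro-3-methoxybenzaldehyde
Product: 8 2-(3-{2-[3,5-dibromo-4-(methoxymethoxy)phenyl]ethenyl}phenoxy)-3-methoxybenzaldehyde (E/Z mixture)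
Conditions: K2CO3, DMF, 120 °C
Reagents that add atoms: none
Why: SNAr by addition–elimination: the ortho formyl group stabilises the Meisenheimer adduct and fluoride is the best leaving group for this mechanism, while the unactivated C–Br bonds, the MOM acetal and the alkene are inert to carbonate in DMF.

Step 5
Reactants: 9 3,5-dichloro-4-hydroxybenzaldehyde
Product: 10 3,5-dichloro-4-(methoxymethoxy)benzaldehyde
Conditions: MOMCl, K2CO3, acetone, 0 °C to rt
Reagents that add atoms: chloromethyl methyl ether (MOMCl), COCCl
Why: The same Williamson-type O-alkylation as in step 2 masks the ring B phenol with a group that tolerates hydride, ylide and carbonate and that leaves later together with the ring A group.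

Step 6
Reactants: 10 3,5-dichloro-4-(methoxymethoxy)benzaldehyde
Product: 11 [3,5-dichloro-4-(methoxymethoxy)phenyl]methanol
Conditions: NaBH4, MeOH, 0 °C
Reagents that add atoms: none
Why: Borohydride reduction of an aromatic aldehyde to the benzylic alcohol, to which aryl chlorides and the MOM acetal are inert.

Step 7
Reactants: 11 [3,5-dichloro-4-(methoxymethoxy)phenyl]methanol
Product: 13 [3,5-dichloro-4-(methoxymethoxy)benzyl]triphenylphosphonium bromide, via benzylic bromide 12 (not isolated)
Conditions: PPh3 (2.3 equiv), NBS (1.1 equiv), THF, 0 °C; then reflux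
Reagents that add atoms: N-bromosuccinimide, O=C1CCC(=O)N1Br; triphenylphosphine, c1ccc(cc1)P(c1ccccc1)c1ccccc1
Why: Appel-type bromination with the PPh3–NBS adduct runs under neutral conditions that spare the acid-labile MOM ether (PBr3 or PPh3·HBr would not), and the excess phosphine in the flask is then quaternised by the benzylic bromide in an SN2 reaction, the salt being expected to crystallise away from Ph3PO and succinimide.

Step 8
Reactants: 13 [3,5-dichloro-4-(methoxymethoxy)benzyl]triphenylphosphonium bromide; 8 2-(3-{2-[3,5-dibromo-4-(methoxymethoxy)phenyl]ethenyl}phenoxy)-3-methoxybenzaldehyde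
Product: 15 1,3-dibromo-5-{2-[3-(2-{2-[3,5-dichloro-4-(methoxymethoxy)phenyl]ethenyl}-6-methoxyphenoxy)phenyl]ethenyl}-2-(methoxymethoxy)benzene (open-chain A–D–C–B bis-stilbene; E/Z mixture at both alkenes), via ring B benzylidene ylide 14 (not isolated)
Conditions: KOtBu (1.1 equiv), THF, 0 °C; then 8, 0 °C to rt
Reagents that add atoms: none
Why: Wittig olefination of the hindered but non-enolisable ring C aldehyde with the semi-stabilised ring B ylide completes the A–D–C–B carbon chain, again with no need to control alkene geometry.

Step 9
Reactants: 15 open-chain A–D–C–B bis-stilbene bis-MOM ether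
Product: 16 1,3-dibromo-5-{2-[3-(2-{2-[3,5-dichloro-4-(methoxymethoxy)phenyl]ethyl}-6-methoxyphenoxy)phenyl]ethyl}-2-(methoxymethoxy)benzene (open-chain bis-bibenzyl bis-MOM ether)
Conditions: TsNHNH2 (excess, in portions), NaOAc, DME–H2O, reflux
Reagents that add atoms: none
Why: Diimide reduction (concerted syn transfer of two hydrogens from HN=NH released from TsNHNH2) saturates both stilbene double bonds and, unlike hydrogenation on palladium, cannot cleave C–Br or C–Cl bonds, while the acetate buffer keeps the MOM ethers intact.

Step 10
Reactants: 16 open-chain bis-bibenzyl bis-MOM ether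
Product: 17 2,6-dibromo-4-{2-[3-(2-{2-[3,5-dichloro-4-hydroxyphenyl]ethyl}-6-methoxyphenoxy)phenyl]ethyl}phenol (seco bisphenol: ring A dibromophenol, ring B dichlorophenol, ring C methyl ether)
Conditions: conc. HCl (cat.), MeOH–THF, 50 °C
Reagents that add atoms: none
Why: Acid-catalysed acetal exchange removes both MOM groups, helped by the good leaving-group character of the dihalophenols, whereas the ring C methyl ether, the diaryl ether and the aryl halides do not react with dilute methanolic HCl.

Step 11
Reactants: 17 seco bisphenol
Product: 20 bromo dichloro marchantin C ring C methyl ether (ring A: C1 OH and C6 Br; ring B: C2 and C6 Cl; ring C: C3 OMe), via ipso-bromo ortho-dienone 18 (not isolated), via 4-methoxy para-dienone 19 (not isolated)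
Conditions: Tl(NO3)3·3H2O (2.5 equiv), MeOH–THF (4:1), 1 mM, 0 °C to rt; concentrate; then Zn dust, AcOH, rt
Reagents that add atoms: none
Why: Trivalent thallium engages the ring A 2,6-dibromophenol, the more easily oxidised of the two phenols (oxidation potentials of 2,6-dihalo-4-alkylphenols rise iodo < bromo < chloro), removes two electrons, and the ring B hydroxyl captures the phenoxenium-type species at a bromine-bearing ortho carbon to give ipso adduct 18. The doubly activated tertiary C–Br bond of 18 ionises and methanol adds at C4, so the material rests, shielded from further oxidation, as quinol ether 19 at the same oxidation level, and zinc in acetic acid then supplies two electrons, expels methoxide (or bromide from any remaining 18) and restores the ring A phenol in 20; the bromine is thus expected to leave as bromide by way of 19 and not necessarily by direct attack of zinc on C–Br. The closest known reaction is the Tl(NO3)3 or anodic coupling of o,o'-dihalophenols to isodityrosine-type diaryl ethers with a reductive zinc work-up, which is established for open-chain dimers and for 14- to 17-membered macrocycles. The one new ring closes as an end-to-end macroetherification, O of ring B onto C2 of ring A (18 atoms along the shortest path), helped by millimolar dilution against dimerisation, and because C2 and C6 of ring A are equivalent this direction of coupling can give one constitution only. Halogens occupy all four ortho positions and alkyl groups both para positions, so C–C coupling has no open site, ring C is silent as its methyl ether, and simple methanol capture at C4 of either phenol is reversed by the zinc step and only returns 17. The selectivity needed is ring A as acceptor and ring B as oxygen donor, which rests on the lower oxidation potential of the bromophenol and on bromide being the better leaving group from the ipso adduct, and no stereocentre is at stake since the sp3 centres of 18 and 19 vanish on rearomatisation.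

Step 12
Reactants: 20 bromo dichloro marchantin C ring C methyl ether
Product: 21 marchantin C ring C methyl ether (C3 of ring C OMe, C1 of ring A OH)
Conditions: H2 (balloon), 10% Pd/C, NaOAc, MeOH–EtOAc, rt
Reagents that add atoms: none
Why: Catalytic hydrodehalogenation on palladium with acetate as acid scavenger is the usual sequel to halogen-steered phenol couplings and removes the C–Br and both C–Cl bonds, and the molecule holds nothing else that hydrogen can reduce under these conditions.

Step 13
Reactants: 21 marchantin C ring C methyl ether
Product: 22 marchantin C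
Conditions: BBr3, CH2Cl2, −78 °C to rt; then H2O
Reagents that add atoms: none
Why: BBr3 demethylation of an aryl methyl ether (O-complexation, then SN2 attack of bromide on the methyl carbon) frees the ring C phenol, and the two diaryl ether bridges survive because neither of their carbons can undergo that substitution.

Compound list
1 | 3-hydroxybenzyl alcohol | OCc1cccc(O)c1 | starting material
2 | (3-hydroxybenzyl)triphenylphosphonium bromide | Oc1cccc(C[P+](c2ccccc2)(c2ccccc2)c2ccccc2)c1.[Br-] | intermediate
3 | 3,5-dibromo-4-hydroxybenzaldehyde | O=Cc1cc(Br)c(O)c(Br)c1 | starting material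
4 | 3,5-dibromo-4-(methoxymethoxy)benzaldehyde | O=Cc1cc(Br)c(OCOC)c(Br)c1 | intermediate
5 | potassium 3-[(triphenylphosphoranylidene)methyl]phenolate (phenoxide ylide, not isolated) | [K+].[O-]c1cccc(C=P(c2ccccc2)(c2ccccc2)c2ccccc2)c1 | intermediate
6 | 3-{2-[3,5-dibromo-4-(methoxymethoxy)phenyl]ethenyl}phenol (E/Z mixture) | Oc1cccc(C=Cc2cc(Br)c(OCOC)c(Br)c2)c1 | intermediate
7 | 2-fluoro-3-methoxybenzaldehyde | COc1cccc(C=O)c1F | starting material
8 | 2-(3-{2-[3,5-dibromo-4-(methoxymethoxy)phenyl]ethenyl}phenoxy)-3-methoxybenzaldehyde (E/Z mixture) | O=Cc1cccc(OC)c1Oc1cccc(C=Cc2cc(Br)c(OCOC)c(Br)c2)c1 | intermediate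
9 | 3,5-dichloro-4-hydroxybenzaldehyde | O=Cc1cc(Cl)c(O)c(Cl)c1 | starting material
10 | 3,5-dichloro-4-(methoxymethoxy)benzaldehyde | O=Cc1cc(Cl)c(OCOC)c(Cl)c1 | intermediate
11 | [3,5-dichloro-4-(methoxymethoxy)phenyl]methanol | OCc1cc(Cl)c(OCOC)c(Cl)c1 | intermediate
12 | 5-(bromomethyl)-1,3-dichloro-2-(methoxymethoxy)benzene (not isolated) | BrCc1cc(Cl)c(OCOC)c(Cl)c1 | intermediate
13 | [3,5-dichloro-4-(methoxymethoxy)benzyl]triphenylphosphonium bromide | COCOc1c(Cl)cc(C[P+](c2ccccc2)(c2ccccc2)c2ccccc2)cc1Cl.[Br-] | intermediate
14 | [3,5-dichloro-4-(methoxymethoxy)benzylidene]triphenylphosphorane (not isolated) | COCOc1c(Cl)cc(C=P(c2ccccc2)(c2ccccc2)c2ccccc2)cc1Cl | intermediate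
15 | open-chain A–D–C–B bis-stilbene bis-MOM ether (E/Z mixture at both alkenes) | COCOc1c(Br)cc(C=Cc2cccc(Oc3c(OC)cccc3C=Cc3cc(Cl)c(OCOC)c(Cl)c3)c2)cc1Br | intermediate
16 | open-chain bis-bibenzyl bis-MOM ether | COCOc1c(Br)cc(CCc2cccc(Oc3c(OC)cccc3CCc3cc(Cl)c(OCOC)c(Cl)c3)c2)cc1Br | intermediate
17 | seco bisphenol (ring A 2,6-dibromophenol, ring B 2,6-dichlorophenol, ring C methyl ether) | Oc1c(Br)cc(CCc2cccc(Oc3c(OC)cccc3CCc3cc(Cl)c(O)c(Cl)c3)c2)cc1Br | intermediate
18 | macrocyclic 6-aryloxy-2,6-dibromocyclohexa-2,4-dienone in place of ring A (racemic, not isolated) | O=C1C(Br)=CC2=CC1(Br)Oc1c(Cl)cc(cc1Cl)CCc1cccc(OC)c1Oc1cccc(c1)CC2 | intermediate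
19 | macrocyclic 2-aryloxy-6-bromo-4-methoxycyclohexa-2,5-dienone in place of ring A (racemic, not isolated) | O=C1C(Br)=CC2(OC)C=C1Oc1c(Cl)cc(cc1Cl)CCc1cccc(OC)c1Oc1cccc(c1)CC2 | intermediate
20 | bromo dichloro marchantin C ring C methyl ether | Oc1c(Br)cc2cc1Oc1c(Cl)cc(cc1Cl)CCc1cccc(OC)c1Oc1cccc(c1)CC2 | intermediate
21 | marchantin C ring C methyl ether | Oc1ccc2cc1Oc1ccc(cc1)CCc1cccc(OC)c1Oc1cccc(c1)CC2 | intermediate
22 | marchantin C | Oc1ccc2cc1Oc1ccc(cc1)CCc1cccc(O)c1Oc1cccc(c1)CC2 | target

Total step count: 13.
Longest linear sequence: 9 steps (1, 3, 4, 8, 9, 10, 11, 12, 13 from compound 1; the ring B branch 5, 6, 7, 8 to 13 from compound 9 is equally long).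

Steps most likely to fail

Step 11.
- **What may go wrong:** Oxidation may begin at ring B instead of ring A, so that the ether forms in the reverse sense. Chains may couple with one another faster than they fold. Methanol may trap the oxidised ring before the remote hydroxyl arrives. Bromide set loose in an oxidising medium may also halogenate ring C, but step 12 would erase that.
- **Fallback:** It makes the same bond by redox-neutral copper chemistry, and the direction is fixed because only ring A carries C–Br and only ring B carries a free hydroxyl. It sets out from 8.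
- Commercial (4-hydroxybenzyl)triphenylphosphonium bromide is turned with two equivalents of KOtBu into the potassium 4-[(triphenylphosphoranylidene)methyl]phenolate F1.
- This ylide olefinates 8 to the bis-stilbene with a halogen-free ring B phenol F2.
- Diimide as in step 9 gives the saturated open-chain phenol F3.
- An intramolecular Ullmann ether synthesis (CuI, N,N-dimethylglycine, Cs2CO3, dioxane, 100 °C, slow addition) joins the ring B oxygen to one of the two equivalent C–Br carbons of ring A. It gives the macrocyclic bromo MOM ether F4.
- Hydrogenolysis (H2, Pd/C, NaOAc, MeOH) removes the last bromine to give the macrocyclic MOM ether F5.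
- HCl in MeOH frees the ring A phenol, which brings the sequence back to the route at 21.

Step 4.
- **What may go wrong:** The substitution may stall. The fluorine sits between the formyl and methoxy groups, and the methoxy oxygen pushes electron density onto a carbon that must carry negative charge in the adduct. Forcing temperatures may then erode the aldehyde or the MOM ether.
- **Fallback:** The C–O–D ether is made first by copper catalysis, while no other aryl bromide is present, and the order of the two olefinations is inverted. It sets out from 1.
- Ullmann-type coupling of 1 with commercial 2-bromo-3-methoxybenzaldehyde (CuI, picolinic acid, K3PO4, DMSO, 90 °C; the phenol reacts and the benzylic alcohol does not) gives 2-[3-(hydroxymethyl)phenoxy]-3-methoxybenzaldehyde F6.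
- Ylide 14, made as in step 8 with one extra equivalent of base for the free alcohol, converts it into the B–C stilbene benzylic alcohol F7.
- PPh3 and NBS as in step 7 lead through the ring D benzylic bromide F8 to the ring D phosphonium bromide F9.
- KOtBu gives the ring D ylide F10, which olefinates aldehyde 4 and comes back to the route at 15.

Step 12.
- **What may go wrong:** Hydrogenolysis may stop short. The C–Br bond should go quickly, but the two chlorines flank the diaryl ether oxygen inside the macrocycle and may reach the metal surface poorly. Accumulating halide may also slow the catalyst.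
- **Fallback:** The endgame is inverted, and surface hydrogenolysis is replaced by a dissolving-alloy reduction in water. It sets out from 20.
- BBr3 (CH2Cl2, −78 °C to rt) cleaves the methyl ether first and gives bromo dichloro marchantin C F11.
- The bis-phenoxide of F11 dissolves in aqueous NaOH–MeOH, where Ni–Al alloy removes all three halogens. Acidification comes back to the route at 22.

Further compounds
F1 | step 11 | potassium 4-[(triphenylphosphoranylidene)methyl]phenolate | [K+].[O-]c1ccc(C=P(c2ccccc2)(c2ccccc2)c2ccccc2)cc1
F2 | step 11 | bis-stilbene with halogen-free ring B phenol and ring A dibromo MOM ether (E/Z mixture) | Oc1ccc(C=Cc2cccc(OC)c2Oc2cccc(C=Cc3cc(Br)c(OCOC)c(Br)c3)c2)cc1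
F3 | step 11 | saturated open-chain phenol (ring B free phenol, ring A dibromo MOM ether) | Oc1ccc(CCc2cccc(OC)c2Oc2cccc(CCc3cc(Br)c(OCOC)c(Br)c3)c2)cc1
F4 | step 11 | macrocyclic bromo MOM ether (ring A C1 OMOM and C6 Br, ring C C3 OMe) | COCOc1c(Br)cc2cc1Oc1ccc(cc1)CCc1cccc(OC)c1Oc1cccc(c1)CC2
F5 | step 11 | macrocyclic MOM ether (ring A C1 OMOM, ring C C3 OMe) | COCOc1ccc2cc1Oc1ccc(cc1)CCc1cccc(OC)c1Oc1cccc(c1)CC2
F6 | step 4 | 2-[3-(hydroxymethyl)phenoxy]-3-methoxybenzaldehyde | O=Cc1cccc(OC)c1Oc1cccc(CO)c1
F7 | step 4 | B–C stilbene benzylic alcohol (E/Z mixture) | OCc1cccc(Oc2c(OC)cccc2C=Cc2cc(Cl)c(OCOC)c(Cl)c2)c1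
F8 | step 4 | ring D benzylic bromide (E/Z mixture) | BrCc1cccc(Oc2c(OC)cccc2C=Cc2cc(Cl)c(OCOC)c(Cl)c2)c1
F9 | step 4 | ring D phosphonium bromide (E/Z mixture) | [Br-].COCOc1c(Cl)cc(C=Cc2cccc(OC)c2Oc2cccc(C[P+](c3ccccc3)(c3ccccc3)c3ccccc3)c2)cc1Cl
F10 | step 4 | ring D ylide (E/Z mixture) | COCOc1c(Cl)cc(C=Cc2cccc(OC)c2Oc2cccc(C=P(c3ccccc3)(c3ccccc3)c3ccccc3)c2)cc1Cl
F11 | step 12 | bromo dichloro marchantin C (ring A C6 Br, ring B C2 and C6 Cl, both phenols free) | Oc1c(Br)cc2cc1Oc1c(Cl)cc(cc1Cl)CCc1cccc(O)c1Oc1cccc(c1)CC2
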